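The route dismantles the benzene ring of unit A (the styryl-bearing 2,3-dihydrobenzofuran) at C3a–C7a, C4–C5 and C6–C7. It exploits the fact that O1–C2–C3 is a three-atom tether between an ethynyl ether (C7a≡C7) and a silylalkyne (C3a≡C4). C5–C6 with its styryl arm is a conjugated enyne. One ruthenium-catalysed [2+2+2] cycloaddition therefore closes the furan ring and the arene of unit A and delivers the stilbene in a single operation. The precursor is an acyclic anti diyne whose two stereocentres encode the trans ring. It already carries finished unit B, made by the same sequence. Silicon at C4 steers the regiochemistry and later becomes the phenol.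

Key step: step 18

Remark (assumption): the SMILES is read as 2S,3S in unit A and 2′S,3′S in unit B, both rings trans; primed locants belong to unit B, the dihydrobenzofuran bonded through C6′ to C3 of unit A.
Design note: all phenols travel as MOM ethers rather than methyl ethers, so the last step needs only dilute acid and no Lewis-acid demethylation of a stilbene-bearing 2-aryl-dihydrobenzofuran.
Abbreviations: MOMO = methoxymethoxy (OCH2OCH3); BDMS = benzyldimethylsilyl (SiMe2CH2Ph); UB = (2S,3S)-3-[3,5-bis(MOMO)phenyl]-4-(MOMO)-2-[4-(MOMO)phenyl]-2,3-dihydrobenzofuran-6-yl.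

Step 1
Reactants: 1 3,5-dihydroxybenzaldehyde
Product: 2 3,5-bis(MOMO)benzaldehyde
Conditions: MOMCl, iPr2NEt, CH2Cl2, 0 °C→rt
Reagents that add atoms: methoxymethyl chloride, COCCl
Why: Williamson-type O-alkylation of two unhindered phenols under amine base is routine and leaves the aldehyde untouched.

Step 2
Reactants: 3 4-hydroxybenzaldehyde
Product: 4 4-(MOMO)benzaldehyde
Conditions: MOMCl, iPr2NEt, CH2Cl2, 0 °C→rt
Reagents that add atoms: methoxymethyl chloride, COCCl
Why: The same Williamson-type phenol protection as in step 1 applies.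

Step 3
Reactants: 5 benzylchlorodimethylsilane; 6 ethynylmagnesium bromide
Product: 7 benzyl(ethynyl)dimethylsilane
Conditions: THF, 0 °C→rt
Reagents that add atoms: none
Why: Nucleophilic substitution at silicon by the acetylide Grignard reagent gives the terminal silylacetylene that serves both halves of the synthesis.

Step 4
Reactants: 2 3,5-bis(MOMO)benzaldehyde; 7 benzyl(ethynyl)dimethylsilane
Product: 8 (R)-3-BDMS-1-[3,5-bis(MOMO)phenyl]prop-2-yn-1-ol
Conditions: 7, Et2Zn, PhMe, reflux; then (S)-BINOL (20 mol %), Ti(OiPr)4 (50 mol %), Et2O, rt; then 2, rt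
Reagents that add atoms: none
Why: BINOL–titanium-catalysed asymmetric alkynylzinc addition is at its best with aromatic aldehydes, and the (S)-ligand is expected to deliver the alkynyl group to the Si face, which sets the carbinol centre as R.

Step 5
Reactants: 8 (R)-propargylic alcohol
Product: 9 (R)-methanesulfonate of 8
Conditions: MsCl, Et3N, CH2Cl2, −78→−40 °C, used crude
Reagents that add atoms: methanesulfonyl chloride, CS(=O)(=O)Cl
Why: O-sulfonylation leaves the C–O bond intact (retention), and because both ring oxygens are meta to the carbinol carbon the benzylic mesylate should not ionise at low temperature.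

Step 6
Reactants: 9 (R)-mesylate; 4 4-(MOMO)benzaldehyde
Product: 11 anti alcohol (1S,2S)-4-BDMS-2-[3,5-bis(MOMO)phenyl]-1-[4-(MOMO)phenyl]but-3-yn-1-ol, via allenylzinc 10 (not isolated)
Conditions: Pd(OAc)2 (5 mol %), PPh3 (5 mol %), Et2Zn (3 equiv), THF, −78→−20 °C
Reagents that add atoms: none
Why: In this Marshall propargylation Pd(0) displaces the mesylate anti (SN2′), Et2Zn transmetallates with retention to 10, and 10 adds to 4 on its zinc-bearing face through a closed SE2′ transition state, so the R centre is relayed with net inversion into S at C3′ and the cyclic transition state sets C2′ as S (anti).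

Step 7
Reactants: 11 anti alcohol
Product: 13 ethynyl ether of 11 (1S,2S; unit-B diyne), via dichlorovinyl ether 12 (not isolated)
Conditions: KH, THF, 0 °C; Cl2C=CHCl, −50 °C→rt; then n-BuLi (2.3 equiv), −78 °C; MeOH, −78→0 °C; kept cold, used at once
Reagents that add atoms: trichloroethylene, ClC=C(Cl)Cl
Why: This is the trichloroethylene route to alkynyl ethers, known for secondary benzylic alcohols: the alkoxide adds to dichloroacetylene formed in situ, n-BuLi effects dehydrochlorination and Cl/Li exchange, and protonation follows without breaking the C2′–O bond, so both stereocentres persist.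

Step 8
Reactants: 13 unit-B diyne; 14 3,3-diethoxyprop-1-yne
Product: 15 (2S,3S)-4-BDMS-6-(diethoxymethyl)-3-[3,5-bis(MOMO)phenyl]-2-[4-(MOMO)phenyl]-2,3-dihydrobenzofuran
Conditions: Cp*RuCl(cod) (5 mol %), 14 (3 equiv), DCE, rt, slow addition of 13
Reagents that add atoms: none
Why: This [2+2+2] cyclotrimerisation of a 1,6-diyne with a terminal alkyne rehearses step 18: oxidative coupling of the tethered alkynes closes the dihydrofuran, insertion of 14 closes the arene with the acetal meta to the bulky silyl group, and the two sp3 centres are untouched.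

Step 9
Reactants: 15 arylsilane acetal
Product: 17 (2S,3S)-6-(diethoxymethyl)-3-[3,5-bis(MOMO)phenyl]-2-[4-(MOMO)phenyl]-2,3-dihydrobenzofuran-4-ol, via arylsilanol 16 (not isolated)
Conditions: TBAF, THF, 0 °C→rt; then KHCO3, 30% aq H2O2, MeOH, rt→40 °C
Reagents that add atoms: hydrogen peroxide, OO
Why: In this Tamao–Fleming oxidation of a safety-catch silane, fluoride expels benzyl (a better leaving carbanion than the electron-rich aryl group) to unmask silanol 16, whose aryl group then migrates from silicon to peroxide oxygen under basic conditions that spare the acetal and MOM groups.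

Step 10
Reactants: 17 C4′ phenol
Product: 19 unit-B aldehyde UB-CHO, via MOM-protected acetal 18 (not isolated)
Conditions: MOMCl, iPr2NEt, CH2Cl2, 0 °C→rt; then 1 M aq HCl, THF, rt, 30 min
Reagents that add atoms: methoxymethyl chloride, COCCl; water, O
Why: Phenol protection is followed by hydrolysis of the benzaldehyde diethyl acetal, which is cleaved by dilute acid far faster than aryl MOM ethers.

Step 11
Reactants: 19 unit-B aldehyde; 7 benzyl(ethynyl)dimethylsilane
Product: 20 (R)-3-BDMS-1-(UB)prop-2-yn-1-ol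
Conditions: 7, Et2Zn, PhMe, reflux; then (S)-BINOL (20 mol %), Ti(OiPr)4 (50 mol %), Et2O, rt; then 19, rt
Reagents that add atoms: none
Why: The same BINOL–titanium-catalysed asymmetric alkynylzinc addition as in step 4 applies, and since the stereocentres of unit B are remote the (S)-ligand should again direct Si-face attack and set the new carbinol centre as R.

Step 12
Reactants: 20 (R)-propargylic alcohol
Product: 21 (R)-methanesulfonate of 20
Conditions: MsCl, Et3N, CH2Cl2, −78→−40 °C, used crude
Reagents that add atoms: methanesulfonyl chloride, CS(=O)(=O)Cl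
Why: O-sulfonylation proceeds with retention, and O1′ and the C4′ oxygen are both meta to the carbinol carbon, so ionisation is not assisted.

Step 13
Reactants: 21 (R)-mesylate; 4 4-(MOMO)benzaldehyde
Product: 23 anti alcohol (1S,2S)-4-BDMS-1-[4-(MOMO)phenyl]-2-(UB)but-3-yn-1-ol, via allenylzinc 22 (not isolated)
Conditions: Pd(OAc)2 (5 mol %), PPh3 (5 mol %), Et2Zn (3 equiv), THF, −78→−20 °C
Reagents that add atoms: none
Why: This Marshall propargylation runs as in step 6: anti SN2′ palladation, retentive transmetallation and closed SE2′ addition convert the R mesylate into S-configured C3, and the cyclic transition state sets C2 as S (anti), independently of unit B.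

Step 14
Reactants: 23 anti alcohol
Product: 25 ethynyl ether of 23 (1S,2S; key diyne carrying complete unit B), via dichlorovinyl ether 24 (not isolated)
Conditions: KH, THF, 0 °C; Cl2C=CHCl, −50 °C→rt; then n-BuLi (2.3 equiv), −78 °C; MeOH, −78→0 °C; kept cold, used at once
Reagents that add atoms: trichloroethylene, ClC=C(Cl)Cl
Why: The same trichloroethylene route to alkynyl ethers as in step 7 is used; any aryl lithiation next to MOMO groups is simply reversed by the proton quench, and the C2–O bond is never broken.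

Step 15
Reactants: 26 2,4-dihydroxybenzaldehyde
Product: 27 2,4-bis(MOMO)benzaldehyde
Conditions: NaH, DMF, 0 °C; MOMCl, 0 °C→rt
Reagents that add atoms: methoxymethyl chloride, COCCl
Why: In this Williamson-type protection, full deprotonation with NaH overcomes the hydrogen bond that slows alkylation of the 2-hydroxyl group.

Step 16
Reactants: 28 3-bromo-1-(trimethylsilyl)prop-1-yne
Product: 29 diethyl [3-(trimethylsilyl)prop-2-yn-1-yl]phosphonate
Conditions: P(OEt)3, neat, 130 °C
Reagents that add atoms: triethyl phosphite, CCOP(OCC)OCC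
Why: This is a Michaelis–Arbuzov reaction of a reactive propargylic bromide, in which the silyl cap blocks isomerisation to an allene.

Step 17
Reactants: 27 2,4-bis(MOMO)benzaldehyde; 29 propargylic phosphonate
Product: 31 (E)-1-(but-1-en-3-yn-1-yl)-2,4-bis(MOMO)benzene, via silylated enyne 30 (not isolated)
Conditions: LiHMDS, THF, −78 °C; 27, −78 °C→rt; then K2CO3 (cat.), MeOH, rt
Reagents that add atoms: none
Why: Horner–Wadsworth–Emmons olefination with a stabilised propargylic phosphonate anion is E-selective with aromatic aldehydes, and methanolysis of the alkynyl–SiMe3 bond then frees the terminal alkyne.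

Step 18
Reactants: 25 key diyne; 31 enyne
Product: 32 (2S,3S)-4-BDMS-6-[(E)-2,4-bis(MOMO)styryl]-2-[4-(MOMO)phenyl]-3-(UB)-2,3-dihydrobenzofuran
Conditions: Cp*RuCl(cod) (10 mol %), 31 (3 equiv), DCE, rt, 25 added over 3 h, Ar, dark
Reagents that add atoms: none
Why: Cp*RuCl binds both tethered alkynes of 25 and couples them oxidatively to a bicyclic ruthenacycle (C3a–C7a bond), after which the terminal triple bond of 31 inserts and reductive elimination releases the arene (C4–C5 and C6–C7 bonds). The closest known reaction type is the Cp*RuCl- or Rh(I)-catalysed [2+2+2] cycloaddition of 1,6-diynes with terminal monoalkynes, which already covers heteroatom-substituted diynes (ynamide and aryl alkynyl ether tethers) that give indolines and fused benzofurans at room temperature. The dihydrofuran ring closes in the intramolecular oxidative coupling, made easy by the three-atom O1–C2–C3 tether, and the benzene ring closes in the intermolecular insertion and reductive elimination. No stereocentre is created: C2 and C3 are sp3 spectators under neutral conditions, so the anti array of 25 passes unchanged into the trans ring. The styryl group lands at C6, meta to silicon, because the bulky BDMS group on the C4 terminus forces the unsubstituted alkyne carbon of 31 to bond to C4, and the triple bond reacts in preference to the 1,2-disubstituted alkene because terminal alkynes insert much faster. Room temperature, slow addition of 25 and excess 31 protect the benzylic ethynyl ether from sigmatropic or retro-ene loss and suppress self-coupling of the diyne.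

Step 19
Reactants: 32 arylsilane
Product: 34 (2S,3S)-6-[(E)-2,4-bis(MOMO)styryl]-2-[4-(MOMO)phenyl]-3-(UB)-2,3-dihydrobenzofuran-4-ol, via arylsilanol 33 (not isolated)
Conditions: TBAF, THF, 0 °C→rt; then KHCO3, 30% aq H2O2, MeOH, rt→40 °C
Reagents that add atoms: hydrogen peroxide, OO
Why: This Tamao–Fleming oxidation runs as in step 9; O1 is meta to C4 so protodesilylation is not assisted, and nucleophilic basic peroxide does not attack the electron-rich stilbene.

Step 20
Reactants: 34 hepta-MOM phenol
Product: 35 target CNP0186204.1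
Conditions: 1.25 M HCl in MeOH–THF (degassed), rt→40 °C, Ar, dark
Reagents that add atoms: none
Why: Acid-catalysed acetal exchange of the seven aryl MOM ethers with methanol needs only dilute acid near room temperature, under which the thermodynamically preferred trans-dihydrobenzofurans and the E-alkene should keep their configuration.

Compound list
1 | 3,5-dihydroxybenzaldehyde | O=Cc1cc(O)cc(O)c1 | starting material
2 | 3,5-bis(methoxymethoxy)benzaldehyde | O=Cc1cc(OCOC)cc(OCOC)c1 | intermediate
3 | 4-hydroxybenzaldehyde | O=Cc1ccc(O)cc1 | starting material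
4 | 4-(methoxymethoxy)benzaldehyde | O=Cc1ccc(OCOC)cc1 | intermediate
5 | benzylchlorodimethylsilane | C[Si](C)(Cl)Cc1ccccc1 | starting material
6 | ethynylmagnesium bromide | C#C[Mg]Br | starting material
7 | benzyl(ethynyl)dimethylsilane | C#C[Si](C)(C)Cc1ccccc1 | intermediate
8 | (R)-3-BDMS-1-[3,5-bis(MOMO)phenyl]prop-2-yn-1-ol | O[C@@H](C#C[Si](C)(C)Cc1ccccc1)c1cc(OCOC)cc(OCOC)c1 | intermediate
9 | (R)-methanesulfonate of 8 | CS(=O)(=O)O[C@@H](C#C[Si](C)(C)Cc1ccccc1)c1cc(OCOC)cc(OCOC)c1 | intermediate
10 | (aS)-[1-BDMS-3-[3,5-bis(MOMO)phenyl]propa-1,2-dienyl](ethyl)zinc | [H]C(c1cc(OCOC)cc(OCOC)c1)=[C@]=C([Si](C)(C)Cc1ccccc1)[Zn]CC | intermediate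
11 | (1S,2S)-4-BDMS-2-[3,5-bis(MOMO)phenyl]-1-[4-(MOMO)phenyl]but-3-yn-1-ol (anti) | COCOc1ccc([C@@H](O)[C@H](C#C[Si](C)(C)Cc2ccccc2)c2cc(OCOC)cc(OCOC)c2)cc1 | intermediate
12 | (E)-1,2-dichlorovinyl ether of 11 | COCOc1ccc([C@@H](O/C(Cl)=C\Cl)[C@H](C#C[Si](C)(C)Cc2ccccc2)c2cc(OCOC)cc(OCOC)c2)cc1 | intermediate
13 | ethynyl ether of 11 (unit-B diyne) | COCOc1ccc([C@@H](OC#C)[C@H](C#C[Si](C)(C)Cc2ccccc2)c2cc(OCOC)cc(OCOC)c2)cc1 | intermediate
14 | 3,3-diethoxyprop-1-yne (propiolaldehyde diethyl acetal) | C#CC(OCC)OCC | starting material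
15 | (2S,3S)-4-BDMS-6-(diethoxymethyl)-3-[3,5-bis(MOMO)phenyl]-2-[4-(MOMO)phenyl]-2,3-dihydrobenzofuran | CCOC(OCC)c1cc([Si](C)(C)Cc2ccccc2)c2c(c1)O[C@H](c1ccc(OCOC)cc1)[C@H]2c1cc(OCOC)cc(OCOC)c1 | intermediate
16 | C4′ dimethylsilanol derived from 15 | CCOC(OCC)c1cc([Si](C)(C)O)c2c(c1)O[C@H](c1ccc(OCOC)cc1)[C@H]2c1cc(OCOC)cc(OCOC)c1 | intermediate
17 | (2S,3S)-6-(diethoxymethyl)-3-[3,5-bis(MOMO)phenyl]-2-[4-(MOMO)phenyl]-2,3-dihydrobenzofuran-4-ol | CCOC(OCC)c1cc(O)c2c(c1)O[C@H](c1ccc(OCOC)cc1)[C@H]2c1cc(OCOC)cc(OCOC)c1 | intermediate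
18 | C4′ MOM ether of 17 | CCOC(OCC)c1cc(OCOC)c2c(c1)O[C@H](c1ccc(OCOC)cc1)[C@H]2c1cc(OCOC)cc(OCOC)c1 | intermediate
19 | (2S,3S)-3-[3,5-bis(MOMO)phenyl]-4-(MOMO)-2-[4-(MOMO)phenyl]-2,3-dihydrobenzofuran-6-carbaldehyde (UB-CHO) | O=Cc1cc(OCOC)c2c(c1)O[C@H](c1ccc(OCOC)cc1)[C@H]2c1cc(OCOC)cc(OCOC)c1 | intermediate
20 | (R)-3-BDMS-1-(UB)prop-2-yn-1-ol | O[C@@H](C#C[Si](C)(C)Cc1ccccc1)c1cc(OCOC)c2c(c1)O[C@H](c1ccc(OCOC)cc1)[C@H]2c1cc(OCOC)cc(OCOC)c1 | intermediate
21 | (R)-methanesulfonate of 20 | CS(=O)(=O)O[C@@H](C#C[Si](C)(C)Cc1ccccc1)c1cc(OCOC)c2c(c1)O[C@H](c1ccc(OCOC)cc1)[C@H]2c1cc(OCOC)cc(OCOC)c1 | intermediate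
22 | (aS)-[1-BDMS-3-(UB)propa-1,2-dienyl](ethyl)zinc | [H]C(c1cc(OCOC)c2c(c1)O[C@H](c1ccc(OCOC)cc1)[C@H]2c1cc(OCOC)cc(OCOC)c1)=[C@]=C([Si](C)(C)Cc1ccccc1)[Zn]CC | intermediate
23 | (1S,2S)-4-BDMS-1-[4-(MOMO)phenyl]-2-(UB)but-3-yn-1-ol (anti) | COCOc1ccc([C@@H](O)[C@H](C#C[Si](C)(C)Cc2ccccc2)c2cc(OCOC)c3c(c2)O[C@H](c2ccc(OCOC)cc2)[C@H]3c2cc(OCOC)cc(OCOC)c2)cc1 | intermediate
24 | (E)-1,2-dichlorovinyl ether of 23 | COCOc1ccc([C@@H](O/C(Cl)=C\Cl)[C@H](C#C[Si](C)(C)Cc2ccccc2)c2cc(OCOC)c3c(c2)O[C@H](c2ccc(OCOC)cc2)[C@H]3c2cc(OCOC)cc(OCOC)c2)cc1 | intermediate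
25 | ethynyl ether of 23 (anti ethynyl ether–silylalkyne diyne carrying unit B) | COCOc1ccc([C@@H](OC#C)[C@H](C#C[Si](C)(C)Cc2ccccc2)c2cc(OCOC)c3c(c2)O[C@H](c2ccc(OCOC)cc2)[C@H]3c2cc(OCOC)cc(OCOC)c2)cc1 | intermediate
26 | 2,4-dihydroxybenzaldehyde | O=Cc1ccc(O)cc1O | starting material
27 | 2,4-bis(methoxymethoxy)benzaldehyde | O=Cc1ccc(OCOC)cc1OCOC | intermediate
28 | 3-bromo-1-(trimethylsilyl)prop-1-yne | C[Si](C)(C)C#CCBr | starting material
29 | diethyl [3-(trimethylsilyl)prop-2-yn-1-yl]phosphonate | CCOP(=O)(CC#C[Si](C)(C)C)OCC | intermediate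
30 | (E)-[4-[2,4-bis(MOMO)phenyl]but-3-en-1-yn-1-yl]trimethylsilane | C[Si](C)(C)C#C/C=C/c1ccc(OCOC)cc1OCOC | intermediate
31 | (E)-1-(but-1-en-3-yn-1-yl)-2,4-bis(MOMO)benzene | C#C/C=C/c1ccc(OCOC)cc1OCOC | intermediate
32 | (2S,3S)-4-BDMS-6-[(E)-2,4-bis(MOMO)styryl]-2-[4-(MOMO)phenyl]-3-(UB)-2,3-dihydrobenzofuran | COCOc1ccc([C@H]2Oc3cc(/C=C/c4ccc(OCOC)cc4OCOC)cc([Si](C)(C)Cc4ccccc4)c3[C@@H]2c2cc(OCOC)c3c(c2)O[C@H](c2ccc(OCOC)cc2)[C@H]3c2cc(OCOC)cc(OCOC)c2)cc1 | intermediate
33 | C4 dimethylsilanol derived from 32 | COCOc1ccc([C@H]2Oc3cc(/C=C/c4ccc(OCOC)cc4OCOC)cc([Si](C)(C)O)c3[C@@H]2c2cc(OCOC)c3c(c2)O[C@H](c2ccc(OCOC)cc2)[C@H]3c2cc(OCOC)cc(OCOC)c2)cc1 | intermediate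
34 | (2S,3S)-6-[(E)-2,4-bis(MOMO)styryl]-2-[4-(MOMO)phenyl]-3-(UB)-2,3-dihydrobenzofuran-4-ol | COCOc1ccc([C@H]2Oc3cc(/C=C/c4ccc(OCOC)cc4OCOC)cc(O)c3[C@@H]2c2cc(OCOC)c3c(c2)O[C@H](c2ccc(OCOC)cc2)[C@H]3c2cc(OCOC)cc(OCOC)c2)cc1 | intermediate
35 | CNP0186204.1, (2S,3S,2′S,3′S) octaphenol | Oc1ccc([C@H]2Oc3cc(/C=C/c4ccc(O)cc4O)cc(O)c3[C@@H]2c2cc(O)c3c(c2)O[C@H](c2ccc(O)cc2)[C@H]3c2cc(O)cc(O)c2)cc1 | target

Total step count: 20. Longest linear sequence: 15 (steps 1, 4–14, 18–20).

Steps most likely to fail

Step 18.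
- **Risk:** The conjugated enyne may tie up the metal through its diene-like π system or oligomerise. It may insert with the wrong orientation. The bimolecular insertion may also be so slow that the benzylic ethynyl ether is lost by rearrangement first.
- **Fallback:** The stilbene is no longer brought in by the alkyne partner. Setting out from 25, cyclotrimerisation under the conditions of step 8 with commercial diethyl prop-2-yn-1-ylphosphonate, a small non-conjugated alkyne, should give the C6-(diethoxyphosphorylmethyl) arylsilane F1.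
- **Return:** Horner–Wadsworth–Emmons olefination of aldehyde 27 with the anion of F1 (KOt-Bu, THF, 0 °C) then builds the E-alkene and comes back to the route at 32.

Step 7 (step 14 shares the risk).
- **Risk:** The potassium alkoxide may revert to aldehyde and a stabilised propargyl anion, which erodes both stereocentres. It may also strip silicon from the alkyne before it is trapped.
- **Fallback:** No alkoxide is formed. Setting out from 11, formylation with formic acetic anhydride and pyridine gives the formate ester F2. Appel-type dichloromethylenation of the formyl group (PPh3, CCl4, THF, 60 °C) gives the 2,2-dichlorovinyl ether F3.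
- **Return:** n-BuLi (THF, −78 °C) followed by a methanol quench comes back to the route at 13.

Step 6 (step 13 shares the risk).
- **Risk:** The aryl-substituted mesylate may ionise. The allenylzinc may lose configurational integrity before it meets the electron-rich aldehyde. The anti/syn preference may be modest.
- **Fallback:** The transient zinc species is replaced by an isolable, configurationally stable allenylboron reagent. Setting out from 8, methyl chloroformate and pyridine give the (R)-methyl carbonate F4. Copper-catalysed anti-SN2′ borylation (CuOt-Bu, Xantphos, B2pin2, THF, rt) gives the (aR)-allenyl pinacolboronate F5.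
- **Return:** Thermal allenylboration of aldehyde 4 (toluene, 60 °C, aqueous work-up) through a closed six-membered transition state comes back to the route at 11 with the same stereochemical relay.

Further compounds
F1 | step 18 | diethyl {[(2S,3S)-4-BDMS-2-[4-(MOMO)phenyl]-3-(UB)-2,3-dihydrobenzofuran-6-yl]methyl}phosphonate | COCOc1ccc([C@H]2Oc3cc(CP(=O)(OCC)OCC)cc([Si](C)(C)Cc4ccccc4)c3[C@@H]2c2cc(OCOC)c3c(c2)O[C@H](c2ccc(OCOC)cc2)[C@H]3c2cc(OCOC)cc(OCOC)c2)cc1
F2 | step 7 | formate ester of 11 | COCOc1ccc([C@@H](OC=O)[C@H](C#C[Si](C)(C)Cc2ccccc2)c2cc(OCOC)cc(OCOC)c2)cc1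
F3 | step 7 | 2,2-dichlorovinyl ether of 11 | COCOc1ccc([C@@H](OC=C(Cl)Cl)[C@H](C#C[Si](C)(C)Cc2ccccc2)c2cc(OCOC)cc(OCOC)c2)cc1
F4 | step 6 | (R)-methyl carbonate of 8 | COC(=O)O[C@@H](C#C[Si](C)(C)Cc1ccccc1)c1cc(OCOC)cc(OCOC)c1
F5 | step 6 | (aR)-2-[1-BDMS-3-[3,5-bis(MOMO)phenyl]propa-1,2-dienyl]-4,4,5,5-tetramethyl-1,3,2-dioxaborolane | [H]C(c1cc(OCOC)cc(OCOC)c1)=[C@]=C([Si](C)(C)Cc1ccccc1)B1OC(C)(C)C(C)(C)O1
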